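**Retrosynthetic overview**
1. The C14 aldehyde comes last, by SeO2 allylic oxidation of the C10 methyl group of macrocycle 21; this also turns the C1=C10 alkene ring-cis.
2. Key step: the ten-membered ring is closed at C7–C8 by an α-acyloxyalkyl radical adding to a 3-(sulfonylmethyl)butenolide with loss of PhSO2•, which sets C7 and C8, installs the C8 ester and unveils the exo-methylene.
3. The butenolide (formed first) comes from esterification and ring-closing metathesis; the carbocycle is formed second.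
4. The chain is joined at C3–C4 by B-alkyl Suzuki coupling of Z-iodo-dienol 4 with dienol 7.
5. C6 comes from asymmetric alkynylation of crotonaldehyde; the C4=C5 geometry comes from hydroxyl-directed trans-hydroalumination and iodination.

Assumption: germacrane numbering is used for positions (lactone O on C6, C11=C13 exo-methylene, C14 on C10, C15 on C4); "ring-cis/ring-trans" refers to the ten-membered ring.

**Step 1**
Reactants: 1 3-(tert-butoxy)prop-1-yne; 2 (E)-but-2-enal
Product: 3 (2E,4S)-7-(tert-butoxy)hept-2-en-5-yn-4-ol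
Conditions: Me2Zn (3 equiv), (R,R)-ProPhenol (20 mol%), Ph3P=O (40 mol%), toluene, 0 °C
Reagents that add atoms: none
Why: Zinc–ProPhenol catalytic asymmetric alkynylation of an enal is a known 1,2-addition in which the dinuclear zinc alkynylide is delivered to the Re face of the aldehyde, setting the future C6 as 4S by reagent control (ligand sense assigned by analogy and checked at this stage by Mosher ester analysis).

**Step 2**
Reactants: 3 (2E,4S)-7-(tert-butoxy)hept-2-en-5-yn-4-ol
Product: 4 (2E,4S,5Z)-7-(tert-butoxy)-6-iodohepta-2,5-dien-4-ol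
Conditions: NaAlH2(OCH2CH2OMe)2 (Red-Al), THF, 0 °C to 23 °C; EtOAc; then I2, −78 °C
Reagents that add atoms: iodine, II
Why: Alkoxide-directed trans-hydroalumination of the propargylic alcohol puts H on the proximal and Al on the distal alkyne carbon through a five-membered alanate, and iodinolysis with retention gives the Z-vinyl iodide (iodine cis to the carbinol carbon), which fixes the C4=C5 geometry without touching the carbinol centre.

**Step 3**
Reactants: 5 but-3-yn-1-ol; 6 bromoethene (vinyl bromide)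
Product: 7 (3E)-3-methylhexa-3,5-dien-1-ol
Conditions: Me3Al (3 equiv), Cp2ZrCl2 (25 mol%), CH2Cl2, 0 °C to 23 °C; then 6, ZnCl2, Pd(PPh3)4 (5 mol%), THF, 23 °C
Reagents that add atoms: trimethylaluminium, C[Al](C)C
Why: Negishi zirconium-catalysed carboalumination adds methyl and aluminium syn across the terminal alkyne (methyl on the internal carbon), and the alkenylalane is cross-coupled in the same flask with vinyl bromide with retention, giving the E-diene.

**Step 4**
Reactants: 7 (3E)-3-methylhexa-3,5-dien-1-ol; 4 (2E,4S,5Z)-7-(tert-butoxy)-6-iodohepta-2,5-dien-4-ol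
Product: 9 (2E,4S,5E,9E)-6-(tert-butoxymethyl)-10-methyldodeca-2,5,9-triene-4,12-diol, via B-alkyl-9-BBN borane 8 (not isolated)
Conditions: 9-BBN (2.2 equiv), THF, 0 °C to 23 °C; then 4, PdCl2(dppf) (5 mol%), AsPh3, Cs2CO3, DMF/H2O, 23 °C
Reagents that add atoms: none
Why: 9-BBN hydroborates only the terminal vinyl group of the diene (boron at the terminus, the hydroxyl being held as a borinate), and the B-alkyl Suzuki–Miyaura coupling with the Z-vinyl iodide proceeds with retention, forming C3–C4 with C3 cis to C6.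

**Step 5**
Reactants: 10 2-(bromomethyl)prop-2-enoic acid
Product: 11 2-[(phenylsulfonyl)methyl]prop-2-enoic acid
Conditions: PhSO2Na (1.2 equiv), MeOH, 65 °C
Reagents that add atoms: sodium benzenesulfinate, [Na+].[O-]S(=O)c1ccccc1
Why: S-alkylation of the sulfinate by the allylic bromide (SN2 and SN2′ give the same product) furnishes the allyl sulfone that later acts as the radical leaving group.

**Step 6**
Reactants: 9 (2E,4S,5E,9E)-6-(tert-butoxymethyl)-10-methyldodeca-2,5,9-triene-4,12-diol; 11 2-[(phenylsulfonyl)methyl]prop-2-enoic acid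
Product: 13 (2E,4S,5E,9E)-6-(tert-butoxymethyl)-12-[(tert-butyldiphenylsilyl)oxy]-10-methyldodeca-2,5,9-trien-4-yl 2-[(phenylsulfonyl)methyl]prop-2-enoate, via mono-TBDPS ether 12 (not isolated)
Conditions: TBDPSCl (1.05 equiv), imidazole, CH2Cl2, 0 °C; then 11, EDC·HCl, DMAP (10 mol%), 0 °C to 23 °C
Reagents that add atoms: tert-butyldiphenylsilyl chloride, CC(C)(C)[Si](Cl)(c1ccccc1)c1ccccc1
Why: The bulky silyl chloride silylates only the primary hydroxyl, and Steglich esterification then acylates the remaining bis-allylic secondary alcohol with retention at C6.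

**Step 7**
Reactants: 13 (2E,4S,5E,9E)-6-(tert-butoxymethyl)-12-[(tert-butyldiphenylsilyl)oxy]-10-methyldodeca-2,5,9-trien-4-yl 2-[(phenylsulfonyl)methyl]prop-2-enoate
Product: 14 (5R)-5-[(1E,5E)-2-(tert-butoxymethyl)-8-[(tert-butyldiphenylsilyl)oxy]-6-methylocta-1,5-dien-1-yl]-3-[(phenylsulfonyl)methyl]furan-2(5H)-one
Conditions: second-generation Hoveyda–Grubbs catalyst (10 mol%), toluene (5 mM), 80 °C
Reagents that add atoms: none
Why: Ring-closing metathesis between the propenyl group and the 1,1-disubstituted acrylate closes the butenolide with loss of propene, while the trisubstituted chain alkenes do not engage and C6 is unchanged (descriptor becomes R only through a priority change).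

**Step 8**
Reactants: 14 (5R)-5-[(1E,5E)-2-(tert-butoxymethyl)-8-[(tert-butyldiphenylsilyl)oxy]-6-methylocta-1,5-dien-1-yl]-3-[(phenylsulfonyl)methyl]furan-2(5H)-one
Product: 15 (5R)-5-[(1E,5E)-2-(acetoxymethyl)-8-[(tert-butyldiphenylsilyl)oxy]-6-methylocta-1,5-dien-1-yl]-3-[(phenylsulfonyl)methyl]furan-2(5H)-one
Conditions: Ac2O (5 equiv), FeCl3 (10 mol%), Et2O, 0 °C, 30 min
Reagents that add atoms: acetic anhydride, CC(=O)OC(C)=O
Why: In this Ganem-type ether cleavage the FeCl3-activated anhydride acylates the ether oxygen and the tert-butyl cation departs, converting the tert-butyl ether directly into the C15 acetate under base-free conditions that spare the epimerisable butenolide and the TBDPS ether.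

**Step 9**
Reactants: 15 (5R)-5-[(1E,5E)-2-(acetoxymethyl)-8-[(tert-butyldiphenylsilyl)oxy]-6-methylocta-1,5-dien-1-yl]-3-[(phenylsulfonyl)methyl]furan-2(5H)-one
Product: 16 (5R)-5-[(1E,5E)-2-(acetoxymethyl)-8-hydroxy-6-methylocta-1,5-dien-1-yl]-3-[(phenylsulfonyl)methyl]furan-2(5H)-one
Conditions: HF·pyridine, THF/pyridine, 0 °C to 23 °C
Reagents that add atoms: none
Why: Buffered fluoride desilylation removes the primary TBDPS ether without exposing the acetate, the sulfone or the butenolide γ-centre to a strong base.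

**Step 10**
Reactants: 16 (5R)-5-[(1E,5E)-2-(acetoxymethyl)-8-hydroxy-6-methylocta-1,5-dien-1-yl]-3-[(phenylsulfonyl)methyl]furan-2(5H)-one
Product: 17 (5R)-5-[(1E,5E)-2-(acetoxymethyl)-6-methyl-8-oxoocta-1,5-dien-1-yl]-3-[(phenylsulfonyl)methyl]furan-2(5H)-one
Conditions: Dess–Martin periodinane (1.3 equiv), NaHCO3, CH2Cl2, 0 °C; used at once
Reagents that add atoms: none
Why: Buffered Dess–Martin oxidation gives the β,γ-unsaturated aldehyde without moving the double bond into conjugation.

**Step 11**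
Reactants: 17 (5R)-5-[(1E,5E)-2-(acetoxymethyl)-6-methyl-8-oxoocta-1,5-dien-1-yl]-3-[(phenylsulfonyl)methyl]furan-2(5H)-one; 18 (2S)-2-methylbutanoyl chloride
Product: 21 (6R,7R,8R)-15-acetoxy-8-[(2S)-2-methylbutanoyloxy]germacra-1(10),4,11(13)-trien-12,6-olide with 1(10)E (ring-trans) and 4,5 ring-cis geometry, via (2S)-2-methylbutanoyl iodide 19 (not isolated), via α-acyloxy iodide 20 (not isolated)
Conditions: 18, NaI, MeCN, 0 °C; add 17, CH2Cl2, 0 °C, 30 min; dilute with degassed CH2Cl2 to 2 mM; Mn2(CO)10 (1.1 equiv), blue LEDs (456 nm), 23 °C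
Reagents that add atoms: none
Why: Proposed new method: acyl iodide 19 adds across the aldehyde to give α-acyloxy iodide 20, Mn(CO)5• from visible-light homolysis of Mn2(CO)10 abstracts iodine to give a nucleophilic α-acyloxyalkyl radical at C8 which, with no hydrogen donor present and degenerate iodine transfer keeping it alive, closes the ten-membered ring by conjugate addition to C7 of the electron-poor butenolide on the face anti to the C6–C5 bond (trans-fused lactone, 7R), after which the C11 radical expels PhSO2• irreversibly to unveil the exo-methylene; the 8R (8β-ester) centre is expected from the transition state that keeps the acyloxy group on the outer face of the forming ring away from the lactone oxygen, and the E C1=C10 alkene rules out 1,5-hydrogen transfer from C2; the closest known reaction types are Mn2(CO)10/visible-light iodine abstraction from in situ α-acyloxy iodides (ketyl-radical equivalents), radical allylation with allyl sulfones by addition–fragmentation, anti-selective radical addition to 5-substituted butenolides and Porter-type radical macrocyclisation.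

**Step 12**
Reactants: 21 (6R,7R,8R)-15-acetoxy-8-[(2S)-2-methylbutanoyloxy]germacra-1(10),4,11(13)-trien-12,6-olide (1(10)E)
Product: 23 (6R,7R,8R)-15-acetoxy-8-[(2S)-2-methylbutanoyloxy]-14-oxogermacra-1(10),4,11(13)-trien-12,6-olide with both ring alkenes ring-cis (CNP0230988.9), via 14-hydroxy macrocycle 22 (not isolated)
Conditions: SeO2 (0.5 equiv), t-BuOOH (3 equiv), CH2Cl2, 23 °C; filter and concentrate; then Dess–Martin periodinane, NaHCO3, CH2Cl2, 0 °C
Reagents that add atoms: selenium dioxide, O=[Se]=O; tert-butyl hydroperoxide, CC(C)(C)OO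
Why: Riley allylic oxidation (ene reaction then [2,3]-sigmatropic shift) attacks the more electron-rich C1=C10 alkene (C4=C5 is deactivated by its allylic acetate) at the C14 methyl and returns the double bond with C14 trans to C2, that is ring-cis, exactly as in the known parthenolide to melampomagnolide B conversion, and Dess–Martin oxidation of the allylic alcohol gives the enal without affecting the three stereocentres.

**Compound list**
1 | 3-(tert-butoxy)prop-1-yne | C#CCOC(C)(C)C | starting material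
2 | (E)-but-2-enal | C/C=C/C=O | starting material
3 | (2E,4S)-7-(tert-butoxy)hept-2-en-5-yn-4-ol | C/C=C/[C@H](O)C#CCOC(C)(C)C | intermediate
4 | (2E,4S,5Z)-7-(tert-butoxy)-6-iodohepta-2,5-dien-4-ol | C/C=C/[C@H](O)/C=C(\I)COC(C)(C)C | intermediate
5 | but-3-yn-1-ol | C#CCCO | starting material
6 | bromoethene | C=CBr | starting material
7 | (3E)-3-methylhexa-3,5-dien-1-ol | OCC/C(C)=C/C=C | intermediate
8 | 9-[(3E)-6-(9-borabicyclo[3.3.1]nonan-9-yloxy)-4-methylhex-3-en-1-yl]-9-borabicyclo[3.3.1]nonane | C(C/C=C(C)/CCOB1C2CCCC1CCC2)B1C2CCCC1CCC2 | intermediate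
9 | (2E,4S,5E,9E)-6-(tert-butoxymethyl)-10-methyldodeca-2,5,9-triene-4,12-diol | C/C=C/[C@H](O)/C=C(\CC/C=C(C)/CCO)COC(C)(C)C | intermediate
10 | 2-(bromomethyl)prop-2-enoic acid | C=C(CBr)C(=O)O | starting material
11 | 2-[(phenylsulfonyl)methyl]prop-2-enoic acid | C=C(CS(=O)(=O)c1ccccc1)C(=O)O | intermediate
12 | (2E,4S,5E,9E)-6-(tert-butoxymethyl)-12-[(tert-butyldiphenylsilyl)oxy]-10-methyldodeca-2,5,9-trien-4-ol | C/C=C/[C@H](O)/C=C(\CC/C=C(C)/CCO[Si](c1ccccc1)(c1ccccc1)C(C)(C)C)COC(C)(C)C | intermediate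
13 | (2E,4S,5E,9E)-6-(tert-butoxymethyl)-12-[(tert-butyldiphenylsilyl)oxy]-10-methyldodeca-2,5,9-trien-4-yl 2-[(phenylsulfonyl)methyl]prop-2-enoate | C/C=C/[C@H](OC(=O)C(=C)CS(=O)(=O)c1ccccc1)/C=C(\CC/C=C(C)/CCO[Si](c1ccccc1)(c1ccccc1)C(C)(C)C)COC(C)(C)C | intermediate
14 | (5R)-5-[(1E,5E)-2-(tert-butoxymethyl)-8-[(tert-butyldiphenylsilyl)oxy]-6-methylocta-1,5-dien-1-yl]-3-[(phenylsulfonyl)methyl]furan-2(5H)-one | O=C1O[C@H](/C=C(\CC/C=C(C)/CCO[Si](c2ccccc2)(c2ccccc2)C(C)(C)C)COC(C)(C)C)C=C1CS(=O)(=O)c1ccccc1 | intermediate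
15 | (5R)-5-[(1E,5E)-2-(acetoxymethyl)-8-[(tert-butyldiphenylsilyl)oxy]-6-methylocta-1,5-dien-1-yl]-3-[(phenylsulfonyl)methyl]furan-2(5H)-one | O=C1O[C@H](/C=C(\CC/C=C(C)/CCO[Si](c2ccccc2)(c2ccccc2)C(C)(C)C)COC(C)=O)C=C1CS(=O)(=O)c1ccccc1 | intermediate
16 | (5R)-5-[(1E,5E)-2-(acetoxymethyl)-8-hydroxy-6-methylocta-1,5-dien-1-yl]-3-[(phenylsulfonyl)methyl]furan-2(5H)-one | O=C1O[C@H](/C=C(\CC/C=C(C)/CCO)COC(C)=O)C=C1CS(=O)(=O)c1ccccc1 | intermediate
17 | (5R)-5-[(1E,5E)-2-(acetoxymethyl)-6-methyl-8-oxoocta-1,5-dien-1-yl]-3-[(phenylsulfonyl)methyl]furan-2(5H)-one | O=C1O[C@H](/C=C(\CC/C=C(C)/CC=O)COC(C)=O)C=C1CS(=O)(=O)c1ccccc1 | intermediate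
18 | (2S)-2-methylbutanoyl chloride | ClC(=O)[C@@H](C)CC | starting material
19 | (2S)-2-methylbutanoyl iodide | IC(=O)[C@@H](C)CC | intermediate
20 | (3E,7E)-7-(acetoxymethyl)-1-iodo-3-methyl-8-[(2R)-5-oxo-4-[(phenylsulfonyl)methyl]-2,5-dihydrofuran-2-yl]octa-3,7-dien-1-yl (2S)-2-methylbutanoate (both epimers at the iodo carbon) | O=C1O[C@H](/C=C(\CC/C=C(C)/CC(I)OC(=O)[C@@H](C)CC)COC(C)=O)C=C1CS(=O)(=O)c1ccccc1 | intermediate
21 | (6R,7R,8R)-15-acetoxy-8-[(2S)-2-methylbutanoyloxy]germacra-1(10),4,11(13)-trien-12,6-olide, 1(10)E ring-trans, 4,5 ring-cis, trans-fused α-methylene lactone, C10 methyl | C=C1C(=O)O[C@@H]2/C=C(/COC(C)=O)CC/C=C(\C)C[C@@H](OC(=O)[C@@H](C)CC)[C@@H]12 | intermediate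
22 | (6R,7R,8R)-15-acetoxy-14-hydroxy-8-[(2S)-2-methylbutanoyloxy]germacra-1(10),4,11(13)-trien-12,6-olide, both ring alkenes ring-cis | C=C1C(=O)O[C@@H]2/C=C(/COC(C)=O)CC/C=C(/CO)C[C@@H](OC(=O)[C@@H](C)CC)[C@@H]12 | intermediate
23 | (6R,7R,8R)-15-acetoxy-8-[(2S)-2-methylbutanoyloxy]-14-oxogermacra-1(10),4,11(13)-trien-12,6-olide, both ring alkenes ring-cis (CNP0230988.9) | C=C1C(=O)O[C@@H]2/C=C(/COC(C)=O)CC/C=C(/C=O)C[C@@H](OC(=O)[C@@H](C)CC)[C@@H]12 | target

**Step count**
Total: 12 steps. Longest linear sequence: 10 steps (steps 1, 2, 4, 6, 7, 8, 9, 10, 11, 12).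

**Steps most likely to fail**

Step 11 (radical macrocyclisation). Ten-membered closure is slow, the radical could instead attack the C4=C5 alkene (seven- or eight-membered ring), and the C7/C8 diastereoselectivity is a prediction, not a precedent. The fallback sets out from 17 and comes back at 21, and replaces the α-acyloxy radical by a samarium ketyl. Treating 17 with SmI2 (2.5 equiv) and t-BuOH in THF at −78 °C and 1 mM gives a ketyl radical that adds to C7 and expels sulfinate. Chelation of trivalent samarium between the ketyl oxygen and the lactone carbonyl should give (6R,7R,8R)-15-acetoxy-8-hydroxygermacra-1(10)E,4,11(13)-trien-12,6-olide F5, which is acylated with 18 and pyridine to 21. If the 8-epimer (6R,7R,8S)-15-acetoxy-8-hydroxygermacra-1(10)E,4,11(13)-trien-12,6-olide F6 forms instead, Mitsunobu esterification with (2S)-2-methylbutanoic acid (PPh3, DIAD) inverts C8 and also gives 21.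

Step 12 (late allylic oxidation). Oxidation at C3, C9 or C2 could compete, and the diene macrocycle is acid-sensitive. The fallback sets out from 21 and comes back at 23, and uses a singlet-oxygen ene route of the kind that gives the natural 1-hydroperoxy-10(14)-ene germacranolides. Photooxygenation (O2, tetraphenylporphyrin, visible light, CH2Cl2, 0 °C) gives (6R,7R,8R)-15-acetoxy-1-hydroperoxy-8-[(2S)-2-methylbutanoyloxy]germacra-4,10(14),11(13)-trien-12,6-olide F7. Schenck allylic rearrangement (CHCl3, 23 °C) moves the hydroperoxide to the primary position with the trisubstituted ring-cis alkene, giving (6R,7R,8R)-15-acetoxy-14-hydroperoxy-8-[(2S)-2-methylbutanoyloxy]germacra-1(10),4,11(13)-trien-12,6-olide F8. Dehydration with Ac2O and pyridine at 0 °C gives 23.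

Step 4 (diene hydroboration and Suzuki coupling). 9-BBN may not add cleanly to the terminal position of the conjugated diene. The fallback sets out from 5 and comes back at 12, and avoids the diene altogether. Silylation of 5 (TBDPSCl, imidazole) gives tert-butyl(but-3-yn-1-yloxy)diphenylsilane F1. Carboalumination (Me3Al, Cp2ZrCl2), ate formation with n-BuLi and opening of ethylene oxide give (3E)-6-[(tert-butyldiphenylsilyl)oxy]-4-methylhex-3-en-1-ol F2. I2, PPh3 and imidazole give (3E)-tert-butyl[(6-iodo-3-methylhex-3-en-1-yl)oxy]diphenylsilane F3. Treatment with t-BuLi then B-methoxy-9-BBN gives lithium B-alkyl-B-methoxy-9-borabicyclo[3.3.1]nonan-9-uide F4, which is coupled with 4 (PdCl2(dppf), AsPh3, K3PO4, DMF, 23 °C) to give 12; this is esterified with 11 as in step 6 without the silylation stage.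

**Further compounds**
F1 | step 4 | tert-butyl(but-3-yn-1-yloxy)diphenylsilane | C#CCCO[Si](c1ccccc1)(c1ccccc1)C(C)(C)C
F2 | step 4 | (3E)-6-[(tert-butyldiphenylsilyl)oxy]-4-methylhex-3-en-1-ol | OCC/C=C(C)/CCO[Si](c1ccccc1)(c1ccccc1)C(C)(C)C
F3 | step 4 | (3E)-tert-butyl[(6-iodo-3-methylhex-3-en-1-yl)oxy]diphenylsilane | ICC/C=C(C)/CCO[Si](c1ccccc1)(c1ccccc1)C(C)(C)C
F4 | step 4 | lithium B-alkyl-B-methoxy-9-borabicyclo[3.3.1]nonan-9-uide | [Li+].CO[B-]1(CC/C=C(C)/CCO[Si](c2ccccc2)(c2ccccc2)C(C)(C)C)C2CCCC1CCC2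
F5 | step 11 | (6R,7R,8R)-15-acetoxy-8-hydroxygermacra-1(10)E,4,11(13)-trien-12,6-olide | C=C1C(=O)O[C@@H]2/C=C(/COC(C)=O)CC/C=C(\C)C[C@@H](O)[C@@H]12
F6 | step 11 | (6R,7R,8S)-15-acetoxy-8-hydroxygermacra-1(10)E,4,11(13)-trien-12,6-olide | C=C1C(=O)O[C@@H]2/C=C(/COC(C)=O)CC/C=C(\C)C[C@H](O)[C@@H]12
F7 | step 12 | (6R,7R,8R)-15-acetoxy-1-hydroperoxy-8-[(2S)-2-methylbutanoyloxy]germacra-4,10(14),11(13)-trien-12,6-olide | C=C1C(=O)O[C@@H]2/C=C(/COC(C)=O)CCC(OO)C(=C)C[C@@H](OC(=O)[C@@H](C)CC)[C@@H]12
F8 | step 12 | (6R,7R,8R)-15-acetoxy-14-hydroperoxy-8-[(2S)-2-methylbutanoyloxy]germacra-1(10),4,11(13)-trien-12,6-olide | C=C1C(=O)O[C@@H]2/C=C(/COC(C)=O)CC/C=C(/COO)C[C@@H](OC(=O)[C@@H](C)CC)[C@@H]12
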